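# Proposed total synthesis of gnetofuran A, (2R,3S) enantiomer

## Structural features

Gnetofuran A is a 2,3-dihydrobenzofuran. Ring A is fused to the oxygen heterocycle (O1, C2, C3, C3a, C7a), carries a methoxy group at C7 and, at C5, an E-configured ethene bridge to a resorcinol ring (ring C). C2 bears O1 and ring B (4-hydroxy-3-methoxyphenyl); C3 is bonded to C3a of ring A and bears the hydroxymethyl arm C9. C2 (R) and C3 (S) are the only stereocentres; they are adjacent and trans. Because ring B has a free para-hydroxyl group, the O1–C2 bond can ionise reversibly to a para-quinone methide. C2 is therefore mobile under acid or strong base and settles trans to C9, whereas C3 carries no heteroatom and cannot be corrected later. The fragile elements are the three phenols, the electron-rich stilbene (light, oxidants, strong acid), the para-hydroxybenzyl aryl ether O1–C2, and the possible loss of C9 as formaldehyde from a cation at C2. The real difficulty is the absolute configuration at C3, a carbon flanked by two different aryl-bearing positions. The key step exploits that C2 and C3 are neighbouring sp3 carbons, each carrying one aryl group (ring B on C2, ring A through C3a on C3), with C9 on C3 and a heteroatom on C2. The unit C2–C3–C9 thus maps onto a three-carbon E-alkenylboron reagent across which both aryl groups are added.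

## Logic of the disconnections

**29 back to 28, then 21 + 26 (via 27).** No skeletal bond is cut between 29 and 28; four silyl ethers are removed last so that the polyphenol exists only once. In 28 the C=C bond of the stilbene is cut. This is the most convergent cut, it gives E geometry from a stabilised phosphonate, and it lets ring C arrive as a cheap symmetric unit. The forward step needs base-tolerant protecting groups of one kind on both partners and a substrate with no base-labile stereocentre; C3–H of 21 is meta to the formyl group and not acidified.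

**21 back to 20, 19 and 18.** No bond is cut; the C5 substituent is adjusted from ester to aldehyde and the phenol and primary alcohol are capped. The ester is kept up to 18 because it is the spectator that survives the borate and palladium chemistry. The price is a reduction–oxidation pair and one silylation.

**18 back to 15 (via 16 and 17).** The O1–C2 bond is cut. C2 is a para-hydroxybenzylic position, so this bond forms reversibly through 17 and ends trans under the control of C3. The gain is large: the heterocycle opens to an acyclic 1,2-diarylpropane in which only C3 must be controlled. The forward step needs a leaving oxygen on C2, an acid-labile mask on the ring A phenol, and acid that does not eliminate C3–H or C9.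

**15 back to 14.** The C2–O bond is exchanged for C2–B. Oxidation of a C–B bond is stereoretentive and mild, so boron is a masked hydroxyl. The forward step needs an oxidant that spares the methyl ester.

**14 back to 13, then 12 + 6 + 11.** Two bonds are cut: C2–ring B and C3–C3a. Both aryl–C(sp3) bonds and the C3 stereocentre arise in one catalytic enantioselective event, and the molecule falls into three fragments each one to three steps from commercial material. The forward step needs complete ate-complex formation, a metallate shift faster than direct aryl transfer, and a catalyst that selects one alkene face.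

**6 back to 2 + 4 (via 5), 2 back to 1, 4 back to 3.** The C–B bond is cut (syn hydroboration of a terminal alkyne fixes E geometry), then the B–O bonds (exchange of diol) and the O–Si bond. The hindered diol comes from double methyl addition to a diketone. The forward step needs regioselective hydroboration and clean ester exchange.

**12 back to 8 and 7.** The C–Li bond comes from C–Br, and the phenol is masked as an acetal. The forward step needs exchange at low temperature and a protecting group inert to alkyllithium.

**11 back to 10 and 9.** The O–S bond of the triflate at O3 and the acetal at O4 are cut. The forward step needs regioselective protection of O4, which rests on the higher acidity of the hydroxyl para to the ester.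

**26 back to 25, 24, 23 and 22.** The P–C bond is cut (Arbuzov), then C–Br, then the oxidation level and the silyl ethers. All are standard operations on a symmetric ring.

## Other disconnections considered

**Alternative 1:** The cut is C2–C3. In the forward step Rh2(DOSP)4 (the enantiomer matched to a lactamide auxiliary carried by the substrate) converts the aryldiazoacetate A2 into a donor/acceptor carbenoid. This inserts into a benzylic C–H bond of the ring B methylene ether and closes the dihydrofuran, giving A1.
- In its favour: ring and both stereocentres form in one step; O1–C2 is never broken, so C2 is made once and kept; the ester on C3 becomes C9 by reduction. The C5 bromide allows a Heck coupling with styrene A3 that gives the E-stilbene without any aldehyde adjustment.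
- Against it here: such 1,5-insertions normally favour the cis product. Reaching trans needs either a matched pair of stoichiometric lactamide auxiliary (of the enantiomeric series that gives the 2R,3R ring of A1) and chiral catalyst or a later epimerisation at C3. The auxiliary must be attached and removed, a diazo compound must be made and handled, and oxonium ylide formation at the ether oxygen can compete with insertion.
- Comparison: on structure it is the better plan, since it builds the heterocycle directly and does not sacrifice the C2 configuration. On mechanism it needs two chiral controllers where the chosen plan needs one ligand. On step economy its endgame is shorter (better) and its route to A2 is linear and longer, so the totals should be about equal. It is less convergent.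

**Alternative 2:** The cut removes two C–C bonds of ring C. In the forward step the 3-alkenylcyclobutenone A5 is heated with the silyloxyalkyne A6. The sequence is four-electron ring opening to a vinylketene, [2+2] addition, a second ring opening, six-electron electrocyclisation and tautomerisation, and it gives the resorcinol mono-silyl ether A4.
- In its favour: the resorcinol forms regiospecifically without metal or base, and the E alkene is carried through from A5 and does not depend on olefination selectivity. On this last point it is the equal or better of the chosen plan.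
- Against it here: ring C is symmetric and commercially trivial, so building it de novo solves no problem of this target. The C2/C3 stereocentres must still be made by another strategy. A5 must be assembled on the advanced chiral fragment, and the para-oxygenated benzylic ether must survive prolonged heating.
- Comparison: on structure it addresses the easy part of the molecule. On mechanism the pericyclic cascade is clean and predictable. On step economy it is worse, because several steps on valuable material replace one olefination.

**Alternative 3:** The cut is O1–C2, made oxidatively. In the forward step DDQ abstracts hydride from the C2 methylene of A8, activated by the para-hydroxyl of ring B. The resulting para-quinone methide is captured by the ring A phenol to give A7, which is identical with 18.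
- In its favour: no oxygen is ever installed at C2 and then expelled, which is a real advantage in redox and atom economy. A8 has a single stereocentre that auxiliary alkylation or asymmetric hydrogenation can set. The trans selectivity arises exactly as in the chosen plan, and the endgame from A7 is the same (equal).
- Against it here: DDQ meets two free phenols. The product's C2–H is more activated than the methylene of A8, so over-oxidation to the benzofuran or re-opening is a risk. The quinone methide can also tautomerise toward C3 in the presence of oxidant.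
- Comparison: on structure A8 is simpler than 14 and wastes no stereochemical information (better). On mechanism both plans pass through the same quinone methide; the chosen plan reaches it by ionisation without an oxidant, which is the more tolerant way. On step economy the two are about equal, since A8 needs its own asymmetric step with attachment and removal of a controller.

Key step: step 7

**Remarks on the chemistry (assumptions and corrections)**

- Boron substituent: a pinacol ester on a β-substituted alkenylboron unit is expected to divert to direct Suzuki–Miyaura transfer. The boron therefore carries the hindered cis-1,2-dimethylacenaphthene-1,2-diol ("mac", diol 4) from the start, written B(mac); the carbon skeletons of precursor and product are unchanged.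
- Oxygen bookkeeping at C2: the oxygen delivered by C–B oxidation is not O1. O1 is the ring A phenol oxygen already present in 11, and the boron-derived hydroxyl leaves as water in step 9. The C2 configuration made in step 7 is thus transient; C2 is finally set trans in step 9 under control of C3, which step 7 sets permanently.
- Assumption: both antipodes of the MandyPhos ligand are available. The antipode that places palladium on the alkene face that is Re at the CH2O-bearing carbon (giving (1R,2S)-14) is identified in a pilot run and used.
- Ate complex 13 may be a mixture of isomers at boron; this has no consequence.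

## Steps

Step 1
Reactants: 1 prop-2-yn-1-ol (propargyl alcohol)
Product: 2 tert-butyldimethyl(prop-2-yn-1-yloxy)silane
Conditions: TBSCl, imidazole, CH2Cl2, 0 °C → rt
Reagents that add atoms: tert-butyldimethylsilyl chloride, CC(C)(C)[Si](C)(C)Cl
Why: Standard silyl ether formation on a primary alcohol; the TBS group masks the C9 oxygen through the organometallic steps and falls in the same acid step that frees the phenols.

Step 2
Reactants: 3 acenaphthylene-1,2-dione (acenaphthoquinone)
Product: 4 (1R,2S)-1,2-dimethyl-1,2-dihydroacenaphthylene-1,2-diol (cis, meso; "mac" diol)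
Conditions: AlMe3 (excess), toluene, 0 °C → rt; aq. HCl; recrystallisation
Reagents that add atoms: trimethylaluminium, C[Al](C)C
Why: Twofold 1,2-addition of a methyl organometallic to a 1,2-diketone; the second methyl group should enter anti to the bulky aluminium alkoxide formed first, giving the cis diol, and any trans diol cannot form a five-membered boronate and is removed by crystallisation.

Step 3
Reactants: 2 tert-butyldimethyl(prop-2-yn-1-yloxy)silane; 4 cis-1,2-dimethylacenaphthene-1,2-diol
Product: 6 (6bR,9aS)-8-[(E)-3-(tert-butyldimethylsilyloxy)prop-1-en-1-yl]-6b,9a-dimethyl-6b,9a-dihydroacenaphtho[1,2-d][1,3,2]dioxaborole (the alkenyl-B(mac) ester), via alkenyl catechol boronate 5 (not isolated)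
Conditions: catecholborane (1.05 equiv), neat, 70 °C; then 4, THF, rt
Reagents that add atoms: catecholborane, B1Oc2ccccc2O1
Why: Thermal hydroboration of a terminal alkyne with catecholborane is syn and anti-Markovnikov, which fixes the E geometry and puts boron on the future C2; the labile catechol ester then exchanges with the ditertiary cis-diol (transesterification) to a hindered, chromatography-stable boronic ester.

Step 4
Reactants: 7 4-bromo-2-methoxyphenol
Product: 8 4-bromo-2-methoxy-1-(methoxymethoxy)benzene
Conditions: MOMCl, i-Pr2NEt, CH2Cl2, 0 °C → rt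
Reagents that add atoms: chloromethyl methyl ether, COCCl
Why: O-alkylation of the phenol to the MOM acetal, which is inert to tert-butyllithium at −78 °C and is removed in step 9.

Step 5
Reactants: 9 methyl 3,4-dihydroxy-5-methoxybenzoate
Product: 10 methyl 3-hydroxy-5-methoxy-4-(methoxymethoxy)benzoate
Conditions: MOMCl (1.0 equiv), K2CO3 (1.05 equiv), acetone, 0 °C → rt
Reagents that add atoms: chloromethyl methyl ether, COCCl
Why: Regioselective O-alkylation under mono-deprotonation; the hydroxyl para to the ester (O4) is the more acidic, so one equivalent of mild base forms its phenoxide and MOMCl caps O4, leaving O3–H for the triflate.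

Step 6
Reactants: 10 methyl 3-hydroxy-5-methoxy-4-(methoxymethoxy)benzoate
Product: 11 methyl 3-methoxy-4-(methoxymethoxy)-5-[(trifluoromethanesulfonyl)oxy]benzoate
Conditions: Tf2O, pyridine, CH2Cl2, −10 → 0 °C
Reagents that add atoms: trifluoromethanesulfonic anhydride, O=S(=O)(OS(=O)(=O)C(F)(F)F)C(F)(F)F
Why: Sulfonylation of the remaining phenol gives the aryl triflate; pyridine buffers triflic acid so that the MOM acetal survives.

Step 7
Reactants: 8 4-bromo-2-methoxy-1-(methoxymethoxy)benzene; 6 alkenyl-B(mac) ester; 11 methyl 3-methoxy-4-(methoxymethoxy)-5-[(trifluoromethanesulfonyl)oxy]benzoate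
Product: 14 methyl 3-[(1R,2S)-3-(tert-butyldimethylsilyloxy)-1-[3-methoxy-4-(methoxymethoxy)phenyl]-1-[B(mac)]propan-2-yl]-5-methoxy-4-(methoxymethoxy)benzoate, via aryllithium 12 (not isolated), via lithium borate complex 13 (not isolated)
Conditions: 8, t-BuLi (2.0 equiv), Et2O, −78 °C; 6 (1.05 equiv), THF, −78 °C → rt; then KOTf (KOSO2CF3), Pd(OAc)2 (3 mol %), MandyPhos [1,1′-bis{bis(4-methoxy-3,5-dimethylphenyl)phosphino}-2,2′-bis{α-(dimethylamino)benzyl}ferrocene, antipode as fixed in the remarks] (3.6 mol %), 11 (1.1 equiv), THF, 60 °C
Reagents that add atoms: none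
Why: Bromine–lithium exchange gives 12, which adds to the empty orbital of boron in 6 to form the tetracoordinate ate complex 13. Zerovalent palladium, generated from Pd(OAc)2 and the bisphosphine, inserts into the C–OTf bond of 11; since triflate does not coordinate and bromide is precipitated as KBr, the cationic divalent arylpalladium binds the electron-rich alkene of 13. Palladium then bonds to the CH2O-bearing carbon (future C3) while ring B migrates from boron to the neighbouring carbon (future C2) on the face opposite the metal (1,2-metallate shift), and reductive elimination with retention joins C3 to the ring A carbon. The closest known reaction type is the enantioselective conjunctive cross-coupling of alkenylboron ate complexes with aryl triflates, which also covers E-β-substituted alkenylboronates of hindered diols. No ring is closed. The relative configuration is fixed by the mechanism (anti addition of the two aryl groups across the E alkene) and the absolute configuration by the ligand, which decides the alkene face that carries palladium and so sets C3 (S) directly and C2 (R) as a consequence. The step needs the metallate shift to beat direct transfer of ring B to palladium and β-hydride or β-silyloxy elimination; the bulky mac ester, the triflate leaving group and halide removal secure the first, and fast reductive elimination from the wide-bite-angle ferrocenyl bisphosphine the second. The ester of 11 is safe because no free aryllithium remains once 13 has formed.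

Step 8
Reactants: 14 conjunctive-coupling product (benzylic B(mac) ester)
Product: 15 methyl 3-[(1R,2S)-3-(tert-butyldimethylsilyloxy)-1-hydroxy-1-[3-methoxy-4-(methoxymethoxy)phenyl]propan-2-yl]-5-methoxy-4-(methoxymethoxy)benzoate
Conditions: NaBO3·4H2O, THF/H2O, rt
Reagents that add atoms: sodium perborate (sodium peroxoborate), [Na+].[Na+].O[B-]1(O)OO[B-](O)(O)OO1
Why: Peroxide oxidation of the C–B bond proceeds by 1,2-shift of carbon from boron to oxygen with retention, so C2 carries OH where boron stood; the near-neutral perborate spares the methyl ester, the acetals and the silyl ether.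

Step 9
Reactants: 15 methyl 3-[(1R,2S)-3-(tert-butyldimethylsilyloxy)-1-hydroxy-1-[3-methoxy-4-(methoxymethoxy)phenyl]propan-2-yl]-5-methoxy-4-(methoxymethoxy)benzoate
Product: 18 methyl (2R,3S)-2-(4-hydroxy-3-methoxyphenyl)-3-(hydroxymethyl)-7-methoxy-2,3-dihydro-1-benzofuran-5-carboxylate, via deprotected bisphenol diol 16 (not isolated), via para-quinone methide 17 (not isolated)
Conditions: aq. HCl (ca. 1–2 M final), MeOH/THF, rt → 40 °C
Reagents that add atoms: none
Why: Acid solvolysis removes both MOM acetals and the silyl ether and then ionises the para-hydroxybenzylic C2–OH of 16 to quinone methide 17 (or its protonated form), which the ortho phenol of ring A captures in a 5-exo closure (acid-catalysed cyclodehydration, the classical route to phenylcoumarans). C3 is untouched and directs ring B trans to C9; because the closure is reversible under acid, the more stable trans (2R,3S) isomer should result whatever the C2 configuration of 15. Methanol scavenges formaldehyde as dimethoxymethane, and any benzylic methyl ether re-ionises.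

Step 10
Reactants: 18 methyl (2R,3S)-2-(4-hydroxy-3-methoxyphenyl)-3-(hydroxymethyl)-7-methoxy-2,3-dihydro-1-benzofuran-5-carboxylate
Product: 19 methyl (2R,3S)-2-[4-(tert-butyldimethylsilyloxy)-3-methoxyphenyl]-3-[(tert-butyldimethylsilyloxy)methyl]-7-methoxy-2,3-dihydro-1-benzofuran-5-carboxylate
Conditions: TBSCl, imidazole, DMF, rt
Reagents that add atoms: tert-butyldimethylsilyl chloride, CC(C)(C)[Si](C)(C)Cl
Why: Silylation of the phenol and the primary alcohol gives a hydride- and base-stable intermediate whose protecting groups match those of 26, so that one fluoride step clears all four at the end; silylating the ring B phenol also shuts off the quinone methide pathway at C2.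

Step 11
Reactants: 19 bis-silyl ester
Product: 20 [(2R,3S)-2-[4-(tert-butyldimethylsilyloxy)-3-methoxyphenyl]-3-[(tert-butyldimethylsilyloxy)methyl]-7-methoxy-2,3-dihydro-1-benzofuran-5-yl]methanol
Conditions: i-Bu2AlH, CH2Cl2, −78 → 0 °C; aq. potassium sodium tartrate
Reagents that add atoms: none
Why: Hydride reduction of the aryl methyl ester to the benzylic alcohol; silyl ethers and the cyclic benzylic ether are inert to i-Bu2AlH at low temperature.

Step 12
Reactants: 20 benzylic alcohol
Product: 21 (2R,3S)-2-[4-(tert-butyldimethylsilyloxy)-3-methoxyphenyl]-3-[(tert-butyldimethylsilyloxy)methyl]-7-methoxy-2,3-dihydro-1-benzofuran-5-carbaldehyde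
Conditions: MnO2, CH2Cl2, rt
Reagents that add atoms: none
Why: MnO2 oxidises the electron-rich benzylic alcohol selectively to the aldehyde without over-oxidation and without touching the silyl ethers or C2–H.

Step 13
Reactants: 22 methyl 3,5-dihydroxybenzoate
Product: 23 methyl 3,5-bis(tert-butyldimethylsilyloxy)benzoate
Conditions: TBSCl, imidazole, DMF, rt
Reagents that add atoms: tert-butyldimethylsilyl chloride, CC(C)(C)[Si](C)(C)Cl
Why: Double silylation of the phenols (silyl ether formation) installs the same fluoride-labile groups as in 21.

Step 14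
Reactants: 23 methyl 3,5-bis(tert-butyldimethylsilyloxy)benzoate
Product: 24 [3,5-bis(tert-butyldimethylsilyloxy)phenyl]methanol
Conditions: i-Bu2AlH, CH2Cl2, −78 → 0 °C; aq. potassium sodium tartrate
Reagents that add atoms: none
Why: Ester reduction to the benzyl alcohol with i-Bu2AlH; aryl silyl ethers survive at low temperature.

Step 15
Reactants: 24 [3,5-bis(tert-butyldimethylsilyloxy)phenyl]methanol
Product: 25 1-(bromomethyl)-3,5-bis(tert-butyldimethylsilyloxy)benzene
Conditions: CBr4, PPh3, CH2Cl2, 0 °C
Reagents that add atoms: carbon tetrabromide, BrC(Br)(Br)Br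
Why: Appel bromination converts the benzylic alcohol to the bromide under neutral conditions that spare aryl silyl ethers.

Step 16
Reactants: 25 1-(bromomethyl)-3,5-bis(tert-butyldimethylsilyloxy)benzene
Product: 26 diethyl {[3,5-bis(tert-butyldimethylsilyloxy)phenyl]methyl}phosphonate
Conditions: P(OEt)3, neat, 130 °C
Reagents that add atoms: triethyl phosphite, CCOP(OCC)OCC
Why: Michaelis–Arbuzov reaction of a benzylic bromide; bromoethane distils off and drives the reaction.

Step 17
Reactants: 26 diethyl {[3,5-bis(tert-butyldimethylsilyloxy)phenyl]methyl}phosphonate; 21 aldehyde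
Product: 28 (2R,3S)-5-[(E)-2-[3,5-bis(tert-butyldimethylsilyloxy)phenyl]ethenyl]-2-[4-(tert-butyldimethylsilyloxy)-3-methoxyphenyl]-3-[(tert-butyldimethylsilyloxy)methyl]-7-methoxy-2,3-dihydro-1-benzofuran, via sodium phosphonate carbanion 27 (not isolated)
Conditions: 26, NaN(SiMe3)2, THF, 0 °C; then 21, 0 °C → rt
Reagents that add atoms: none
Why: Horner–Wadsworth–Emmons olefination of an aryl aldehyde with a benzylic phosphonate carbanion; reversible addition and elimination through the more stable oxaphosphetane give the E-stilbene. The amide base is consumed before 21 is added and C3–H is meta to the formyl group, so neither stereocentre is at risk; any incidental loss of an aryl silyl group is harmless because all are removed next.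

Step 18
Reactants: 28 tetrakis-silyl ether
Product: 29 gnetofuran A, 5-[(E)-2-[(2R,3S)-2-(4-hydroxy-3-methoxyphenyl)-3-(hydroxymethyl)-7-methoxy-2,3-dihydro-1-benzofuran-5-yl]ethenyl]benzene-1,3-diol
Conditions: TBAF, AcOH, THF, 0 °C → rt, argon, exclusion of light
Reagents that add atoms: none
Why: Fluoride-mediated cleavage of the three aryl and one alkyl Si–O bonds; acetic acid buffers the phenoxides so that the para-hydroxybenzyl ether O1–C2 does not open and the stilbene polyphenol is not exposed to strong base, air or light.

## Compound list

1 | prop-2-yn-1-ol | C#CCO | starting material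
2 | tert-butyldimethyl(prop-2-yn-1-yloxy)silane | C#CCO[Si](C)(C)C(C)(C)C | intermediate
3 | acenaphthylene-1,2-dione | O=C1C(=O)c2cccc3cccc1c23 | starting material
4 | (1R,2S)-1,2-dimethyl-1,2-dihydroacenaphthylene-1,2-diol (cis, meso) | C[C@]1(O)[C@@](C)(O)c2cccc3cccc1c23 | intermediate
5 | 2-[(E)-3-(tert-butyldimethylsilyloxy)prop-1-en-1-yl]-1,3,2-benzodioxaborole | CC(C)(C)[Si](C)(C)OC/C=C/B1Oc2ccccc2O1 | intermediate (not isolated)
6 | (6bR,9aS)-8-[(E)-3-(tert-butyldimethylsilyloxy)prop-1-en-1-yl]-6b,9a-dimethyl-6b,9a-dihydroacenaphtho[1,2-d][1,3,2]dioxaborole | CC(C)(C)[Si](C)(C)OC/C=C/B1O[C@]2(C)c3cccc4cccc(c34)[C@]2(C)O1 | intermediate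
7 | 4-bromo-2-methoxyphenol | COc1cc(Br)ccc1O | starting material
8 | 4-bromo-2-methoxy-1-(methoxymethoxy)benzene | COCOc1ccc(Br)cc1OC | intermediate
9 | methyl 3,4-dihydroxy-5-methoxybenzoate | COC(=O)c1cc(O)c(O)c(OC)c1 | starting material
10 | methyl 3-hydroxy-5-methoxy-4-(methoxymethoxy)benzoate | COC(=O)c1cc(O)c(OCOC)c(OC)c1 | intermediate
11 | methyl 3-methoxy-4-(methoxymethoxy)-5-[(trifluoromethanesulfonyl)oxy]benzoate | COC(=O)c1cc(OC)c(OCOC)c(OS(=O)(=O)C(F)(F)F)c1 | intermediate
12 | [3-methoxy-4-(methoxymethoxy)phenyl]lithium | [Li]c1ccc(OCOC)c(OC)c1 | intermediate (not isolated)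
13 | lithium [(E)-3-(tert-butyldimethylsilyloxy)prop-1-en-1-yl][3-methoxy-4-(methoxymethoxy)phenyl]borate of diol 4 (configuration at boron undefined) | [Li+].COCOc1ccc([B-]2(/C=C/CO[Si](C)(C)C(C)(C)C)O[C@]3(C)c4cccc5cccc(c45)[C@]3(C)O2)cc1OC | intermediate (not isolated)
14 | methyl 3-[(1R,2S)-3-(tert-butyldimethylsilyloxy)-1-[3-methoxy-4-(methoxymethoxy)phenyl]-1-[B(mac)]propan-2-yl]-5-methoxy-4-(methoxymethoxy)benzoate | COCOc1ccc([C@H](B2O[C@]3(C)c4cccc5cccc(c45)[C@]3(C)O2)[C@H](CO[Si](C)(C)C(C)(C)C)c2cc(C(=O)OC)cc(OC)c2OCOC)cc1OC | intermediate
15 | methyl 3-[(1R,2S)-3-(tert-butyldimethylsilyloxy)-1-hydroxy-1-[3-methoxy-4-(methoxymethoxy)phenyl]propan-2-yl]-5-methoxy-4-(methoxymethoxy)benzoate | COCOc1ccc([C@H](O)[C@H](CO[Si](C)(C)C(C)(C)C)c2cc(C(=O)OC)cc(OC)c2OCOC)cc1OC | intermediate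
16 | methyl 3-[(1R,2S)-1,3-dihydroxy-1-(4-hydroxy-3-methoxyphenyl)propan-2-yl]-4-hydroxy-5-methoxybenzoate | Oc1ccc([C@H](O)[C@H](CO)c2cc(C(=O)OC)cc(OC)c2O)cc1OC | intermediate (not isolated)
17 | methyl 4-hydroxy-3-[(2S)-1-hydroxy-3-(3-methoxy-4-oxocyclohexa-2,5-dien-1-ylidene)propan-2-yl]-5-methoxybenzoate (alkylidene geometry undefined) | COC1=CC(=C[C@H](CO)c2cc(C(=O)OC)cc(OC)c2O)C=CC1=O | intermediate (not isolated)
18 | methyl (2R,3S)-2-(4-hydroxy-3-methoxyphenyl)-3-(hydroxymethyl)-7-methoxy-2,3-dihydro-1-benzofuran-5-carboxylate | COc1cc([C@@H]2Oc3c(OC)cc(C(=O)OC)cc3[C@H]2CO)ccc1O | intermediate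
19 | methyl (2R,3S)-2-[4-(tert-butyldimethylsilyloxy)-3-methoxyphenyl]-3-[(tert-butyldimethylsilyloxy)methyl]-7-methoxy-2,3-dihydro-1-benzofuran-5-carboxylate | COc1cc([C@@H]2Oc3c(OC)cc(C(=O)OC)cc3[C@H]2CO[Si](C)(C)C(C)(C)C)ccc1O[Si](C)(C)C(C)(C)C | intermediate
20 | [(2R,3S)-2-[4-(tert-butyldimethylsilyloxy)-3-methoxyphenyl]-3-[(tert-butyldimethylsilyloxy)methyl]-7-methoxy-2,3-dihydro-1-benzofuran-5-yl]methanol | COc1cc([C@@H]2Oc3c(OC)cc(CO)cc3[C@H]2CO[Si](C)(C)C(C)(C)C)ccc1O[Si](C)(C)C(C)(C)C | intermediate
21 | (2R,3S)-2-[4-(tert-butyldimethylsilyloxy)-3-methoxyphenyl]-3-[(tert-butyldimethylsilyloxy)methyl]-7-methoxy-2,3-dihydro-1-benzofuran-5-carbaldehyde | COc1cc([C@@H]2Oc3c(OC)cc(C=O)cc3[C@H]2CO[Si](C)(C)C(C)(C)C)ccc1O[Si](C)(C)C(C)(C)C | intermediate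
22 | methyl 3,5-dihydroxybenzoate | COC(=O)c1cc(O)cc(O)c1 | starting material
23 | methyl 3,5-bis(tert-butyldimethylsilyloxy)benzoate | COC(=O)c1cc(O[Si](C)(C)C(C)(C)C)cc(O[Si](C)(C)C(C)(C)C)c1 | intermediate
24 | [3,5-bis(tert-butyldimethylsilyloxy)phenyl]methanol | OCc1cc(O[Si](C)(C)C(C)(C)C)cc(O[Si](C)(C)C(C)(C)C)c1 | intermediate
25 | 1-(bromomethyl)-3,5-bis(tert-butyldimethylsilyloxy)benzene | BrCc1cc(O[Si](C)(C)C(C)(C)C)cc(O[Si](C)(C)C(C)(C)C)c1 | intermediate
26 | diethyl {[3,5-bis(tert-butyldimethylsilyloxy)phenyl]methyl}phosphonate | CCOP(=O)(Cc1cc(O[Si](C)(C)C(C)(C)C)cc(O[Si](C)(C)C(C)(C)C)c1)OCC | intermediate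
27 | sodium salt of the α-carbanion of 26 | [Na+].CCOP(=O)([CH-]c1cc(O[Si](C)(C)C(C)(C)C)cc(O[Si](C)(C)C(C)(C)C)c1)OCC | intermediate (not isolated)
28 | (2R,3S)-5-[(E)-2-[3,5-bis(tert-butyldimethylsilyloxy)phenyl]ethenyl]-2-[4-(tert-butyldimethylsilyloxy)-3-methoxyphenyl]-3-[(tert-butyldimethylsilyloxy)methyl]-7-methoxy-2,3-dihydro-1-benzofuran | COc1cc([C@@H]2Oc3c(OC)cc(/C=C/c4cc(O[Si](C)(C)C(C)(C)C)cc(O[Si](C)(C)C(C)(C)C)c4)cc3[C@H]2CO[Si](C)(C)C(C)(C)C)ccc1O[Si](C)(C)C(C)(C)C | intermediate
29 | gnetofuran A, 5-[(E)-2-[(2R,3S)-2-(4-hydroxy-3-methoxyphenyl)-3-(hydroxymethyl)-7-methoxy-2,3-dihydro-1-benzofuran-5-yl]ethenyl]benzene-1,3-diol | COc1cc([C@@H]2Oc3c(OC)cc(/C=C/c4cc(O)cc(O)c4)cc3[C@H]2CO)ccc1O | target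

## Step count and least certain steps

Total: 18 steps. Longest linear sequence: 10 steps (steps 5, 6, 7, 8, 9, 10, 11, 12, 17, 18 from 9; equally steps 1, 3, 7, 8, 9, 10, 11, 12, 17, 18 from 1).

**Step 7 (key step).**
- What may go wrong: direct transfer of ring B from boron to palladium (Suzuki–Miyaura pathway) may outrun the metallate shift, because the alkene is β-substituted and the triflate has an ortho acetal oxygen that can occupy the site needed for alkene binding. β-Hydride or β-silyloxy elimination from the alkylpalladium may compete. Facial selectivity may be eroded by the allylic silyloxy group.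
- Fallback, auxiliary-controlled aldol; it sets out from 11 (and from 8 for the ring B aldehyde) and returns at 18:
  - Stille allylation of 11 (allyltributylstannane, Pd(PPh3)4, LiCl, DMF) should give methyl 3-allyl-5-methoxy-4-(methoxymethoxy)benzoate F1.
  - Oxidative cleavage (OsO4 cat., NaIO4, 2,6-lutidine, dioxane/H2O) gives the arylacetaldehyde F2, and NaClO2/NaH2PO4/2-methyl-2-butene gives the arylacetic acid F3.
  - The mixed pivalic anhydride of F3 acylates lithiated (R)-4-benzyl-1,3-oxazolidin-2-one to give the imide F4.
  - The ring B aldehyde, 3-methoxy-4-(methoxymethoxy)benzaldehyde F5, is obtained by quenching 12 (from 8) with DMF.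
  - The boron enolate of F4 (Bu2BOTf, i-Pr2NEt, CH2Cl2, −78 → 0 °C) adds to F5 in an Evans syn aldol reaction to give the adduct F6. The (R)-auxiliary fixes the α-carbon in the configuration that becomes C3 (S).
  - NaBH4 in THF/H2O releases the auxiliary and gives the diol F7 without touching the methyl benzoate.
  - F7 under the conditions of step 9 converges on 18; the carbinol configuration is again irrelevant.

**Step 3.**
- What may go wrong: incomplete or unselective thermal hydroboration of the propargylic ether, or incomplete exchange of catechol for the hindered diol, leaving a hydrolytically labile boron species.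
- Fallback, stepwise through isolable boron compounds; it sets out from 2 and returns at 6:
  - Cp2ZrHCl-catalysed hydroboration of 2 with pinacolborane gives the pinacol ester F8.
  - Oxidative removal of pinacol (NaIO4, NH4OAc, acetone/H2O) gives the boronic acid F9.
  - Condensation of F9 with 4 over MgSO4 in CH2Cl2 gives 6.

**Step 5.**
- What may go wrong: alkylation at O3 or at both oxygens, if the acidity difference between the two hydroxyls is not translated into selectivity with so reactive an electrophile.
- Fallback, regiocontrol through the dianion and a temporary group; it sets out from 9 and returns at 10: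
  - With NaH (2.2 equiv) in DMSO the more basic O3 phenoxide of the dianion is the more nucleophilic, so benzyl bromide (1 equiv) should give methyl 3-(benzyloxy)-4-hydroxy-5-methoxybenzoate F10.
  - MOMCl/i-Pr2NEt then gives methyl 3-(benzyloxy)-5-methoxy-4-(methoxymethoxy)benzoate F11.
  - Hydrogenolysis over palladium on carbon (H2, EtOAc) frees O3 and gives 10.

**Step 9.**
- What may go wrong: under prolonged protic acid the C2 cation may lose C9 as formaldehyde or C3–H (stilbene formation), formaldehyde released from the acetals may attack the electron-rich rings, and capture by methanol may stall the closure.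
- Fallback, separating deprotection from ring closure; it sets out from 15 and returns at 19:
  - TMSOTf/2,2′-bipyridyl in CH2Cl2 followed by water removes the two aryl MOM groups under nearly neutral conditions and should give the bisphenol that retains the silyl ether, methyl 3-[(1R,2S)-3-(tert-butyldimethylsilyloxy)-1-hydroxy-1-(4-hydroxy-3-methoxyphenyl)propan-2-yl]-4-hydroxy-5-methoxybenzoate F12.
  - Catalytic pyridinium p-toluenesulfonate in dry CH2Cl2 then closes O1–C2 through the quinone methide in the absence of methanol and formaldehyde, giving the trans phenol F13.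
  - Silylation of the ring B phenol (TBSCl, imidazole) gives 19.

## Further compounds

F1 | step 7 | methyl 3-allyl-5-methoxy-4-(methoxymethoxy)benzoate | COC(=O)c1cc(OC)c(OCOC)c(CC=C)c1
F2 | step 7 | methyl 3-methoxy-4-(methoxymethoxy)-5-(2-oxoethyl)benzoate | COC(=O)c1cc(OC)c(OCOC)c(CC=O)c1
F3 | step 7 | 2-[3-methoxy-5-(methoxycarbonyl)-2-(methoxymethoxy)phenyl]acetic acid | COC(=O)c1cc(OC)c(OCOC)c(CC(=O)O)c1
F4 | step 7 | methyl 3-[2-[(4R)-4-benzyl-2-oxo-1,3-oxazolidin-3-yl]-2-oxoethyl]-5-methoxy-4-(methoxymethoxy)benzoate | COC(=O)c1cc(OC)c(OCOC)c(CC(=O)N2[C@H](Cc3ccccc3)COC2=O)c1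
F5 | step 7 | 3-methoxy-4-(methoxymethoxy)benzaldehyde | COCOc1ccc(C=O)cc1OC
F6 | step 7 | methyl 3-[(2R,3R)-1-[(4R)-4-benzyl-2-oxo-1,3-oxazolidin-3-yl]-3-hydroxy-3-[3-methoxy-4-(methoxymethoxy)phenyl]-1-oxopropan-2-yl]-5-methoxy-4-(methoxymethoxy)benzoate | COCOc1ccc([C@H](O)[C@H](C(=O)N3[C@H](Cc4ccccc4)COC3=O)c2cc(C(=O)OC)cc(OC)c2OCOC)cc1OC
F7 | step 7 | methyl 3-[(1R,2S)-1,3-dihydroxy-1-[3-methoxy-4-(methoxymethoxy)phenyl]propan-2-yl]-5-methoxy-4-(methoxymethoxy)benzoate | COCOc1ccc([C@H](O)[C@H](CO)c2cc(C(=O)OC)cc(OC)c2OCOC)cc1OC
F8 | step 3 | tert-butyldimethyl{[(E)-3-(4,4,5,5-tetramethyl-1,3,2-dioxaborolan-2-yl)prop-2-en-1-yl]oxy}silane | CC(C)(C)[Si](C)(C)OC/C=C/B1OC(C)(C)C(C)(C)O1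
F9 | step 3 | [(E)-3-(tert-butyldimethylsilyloxy)prop-1-en-1-yl]boronic acid | CC(C)(C)[Si](C)(C)OC/C=C/B(O)O
F10 | step 5 | methyl 3-(benzyloxy)-4-hydroxy-5-methoxybenzoate | COC(=O)c1cc(OC)c(O)c(OCc2ccccc2)c1
F11 | step 5 | methyl 3-(benzyloxy)-5-methoxy-4-(methoxymethoxy)benzoate | COC(=O)c1cc(OC)c(OCOC)c(OCc2ccccc2)c1
F12 | step 9 | methyl 3-[(1R,2S)-3-(tert-butyldimethylsilyloxy)-1-hydroxy-1-(4-hydroxy-3-methoxyphenyl)propan-2-yl]-4-hydroxy-5-methoxybenzoate | Oc1ccc([C@H](O)[C@H](CO[Si](C)(C)C(C)(C)C)c2cc(C(=O)OC)cc(OC)c2O)cc1OC
F13 | step 9 | methyl (2R,3S)-3-[(tert-butyldimethylsilyloxy)methyl]-2-(4-hydroxy-3-methoxyphenyl)-7-methoxy-2,3-dihydro-1-benzofuran-5-carboxylate | COc1cc([C@@H]2Oc3c(OC)cc(C(=O)OC)cc3[C@H]2CO[Si](C)(C)C(C)(C)C)ccc1O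
A1 | alternative 1 | 1-oxo-1-(pyrrolidin-1-yl)propan-2-yl (2R,3R)-5-bromo-7-methoxy-2-[3-methoxy-4-(triisopropylsilyloxy)phenyl]-2,3-dihydro-1-benzofuran-3-carboxylate (the structures of A1 and A2 do not show the hand of the lactamide auxiliary) | COc1cc([C@@H]2Oc3c(OC)cc(Br)cc3[C@H]2C(=O)OC(C)C(=O)N4CCCC4)ccc1O[Si](C(C)C)(C(C)C)C(C)C
A2 | alternative 1 | 1-oxo-1-(pyrrolidin-1-yl)propan-2-yl 2-[5-bromo-3-methoxy-2-{[3-methoxy-4-(triisopropylsilyloxy)phenyl]methoxy}phenyl]-2-diazoacetate | COc1cc(COc2c(OC)cc(Br)cc2C(=[N+]=[N-])C(=O)OC(C)C(=O)N3CCCC3)ccc1O[Si](C(C)C)(C(C)C)C(C)C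
A3 | alternative 1 | 1-ethenyl-3,5-bis(tert-butyldimethylsilyloxy)benzene | C=Cc1cc(O[Si](C)(C)C(C)(C)C)cc(O[Si](C)(C)C(C)(C)C)c1
A4 | alternative 2 | 3-[(E)-2-[(2R,3S)-7-methoxy-2-[3-methoxy-4-(methoxymethoxy)phenyl]-3-[(triisopropylsilyloxy)methyl]-2,3-dihydro-1-benzofuran-5-yl]ethenyl]-5-(triisopropylsilyloxy)phenol | COCOc1ccc([C@@H]2Oc3c(OC)cc(/C=C/c4cc(O)cc(O[Si](C(C)C)(C(C)C)C(C)C)c4)cc3[C@H]2CO[Si](C(C)C)(C(C)C)C(C)C)cc1OC
A5 | alternative 2 | 3-[(E)-2-[(2R,3S)-7-methoxy-2-[3-methoxy-4-(methoxymethoxy)phenyl]-3-[(triisopropylsilyloxy)methyl]-2,3-dihydro-1-benzofuran-5-yl]ethenyl]cyclobut-2-en-1-one | COCOc1ccc([C@@H]2Oc3c(OC)cc(/C=C/C4=CC(=O)C4)cc3[C@H]2CO[Si](C(C)C)(C(C)C)C(C)C)cc1OC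
A6 | alternative 2 | (ethynyloxy)triisopropylsilane | C#CO[Si](C(C)C)(C(C)C)C(C)C
A7 | alternative 3 | methyl (2R,3S)-2-(4-hydroxy-3-methoxyphenyl)-3-(hydroxymethyl)-7-methoxy-2,3-dihydro-1-benzofuran-5-carboxylate | COc1cc([C@@H]2Oc3c(OC)cc(C(=O)OC)cc3[C@H]2CO)ccc1O
A8 | alternative 3 | methyl 4-hydroxy-3-[(2S)-1-hydroxy-3-(4-hydroxy-3-methoxyphenyl)propan-2-yl]-5-methoxybenzoate | COc1cc(C[C@H](CO)c2cc(C(=O)OC)cc(OC)c2O)ccc1O
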